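**Plan**

Numbering: flavan locants are used. In the B ring, C1' bears C2, C2' bears the prenyl group, C3'/C4' are the pyran fusion atoms (oxygen on C4'), C5' bears OH and C6' bears H. The pyran carbons are C2''(Me2), C3'' and C4''. These locants are kept for all precursors.
Enabling feature: each C5 unit lies one pericyclic relay from a phenolic oxygen. The pyran spans O4'/C3' (the other ortho carbon, C5', is blocked by oxygen). The 1,1-dimethylallyl group sits on C6, ortho to O7, whose para carbon C4a is alkylated. The linear prenyl group sits on C2', para to O5'.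
First cut: C3'–C4'' (pyran), C6–CMe2 and C2'–CH2 are cut together. All three units return to O4', O7 and O5', which gives the isomeric tri-ether 11.
Second cut: 11 is cut at O1–C2 (Mitsunobu) and at C3–C4 (Claisen–Schmidt, then C=C/C=O reduction). This leads to acetophenone 5 and salicylaldehyde 7, each made from a commercial dihydroxyarene by regioselective O-alkylation.
Ring order forward: both benzene rings are bought, the chroman ring closes in step 6, and the 2H-pyran ring closes last in step 7.
Stereochemistry: C2 is set as the (R)-carbinol by Ru/(R,R)-TsDPEN transfer hydrogenation and inverted to (2S) in the Mitsunobu closure. Step 7 does not touch it.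

Key step: step 7

**Step 1**
Reactants: 1 3,4-dihydroxyacetophenone; 2 3-chloro-3-methylbut-1-yne
Product: 3 1-[3-hydroxy-4-(2-methylbut-3-yn-2-yloxy)phenyl]ethanone
Conditions: 2 (1.2 equiv), DBU (1.05 equiv), CuCl2·2H2O (1 mol %), MeCN, 0 °C, N2
Reagents that add atoms: 3-chloro-3-methylbut-1-yne (compound 2), C#CC(C)(C)Cl
Why: Copper-catalysed propargylic etherification (Williamson type), in which one equivalent of base ionises only the 4-OH, acidified by the para acetyl group, so the tertiary propargylic electrophile should be taken up at O4 and the 3-OH left free.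

**Step 2**
Reactants: 3; 4 prenyl bromide (1-bromo-3-methylbut-2-ene)
Product: 5 1-[3-(3-methylbut-2-enyloxy)-4-(2-methylbut-3-yn-2-yloxy)phenyl]ethanone
Conditions: 4 (1.2 equiv), K2CO3, acetone, reflux
Reagents that add atoms: prenyl bromide (compound 4), CC(C)=CCBr
Why: Williamson ether synthesis on the one remaining phenol with a reactive allylic bromide, to which the ketone and the terminal alkyne are inert under K2CO3 in acetone.

**Step 3**
Reactants: 6 2,4-dihydroxybenzaldehyde; 4 prenyl bromide
Product: 7 2-hydroxy-4-(3-methylbut-2-enyloxy)benzaldehyde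
Conditions: 4 (1.05 equiv), K2CO3 (1.0 equiv), acetone, reflux
Reagents that add atoms: prenyl bromide (compound 4), CC(C)=CCBr
Why: Regioselective Williamson ether synthesis, because the 2-OH is held in a hydrogen bond to the formyl oxygen and the 4-OH is therefore alkylated first.

**Step 4**
Reactants: 5; 7
Product: 8 (E)-3-[2-hydroxy-4-(3-methylbut-2-enyloxy)phenyl]-1-[3-(3-methylbut-2-enyloxy)-4-(2-methylbut-3-yn-2-yloxy)phenyl]prop-2-en-1-one
Conditions: KOH, EtOH, 25–40 °C; then AcOH to pH 6, 0 °C
Reagents that add atoms: none
Why: Claisen–Schmidt condensation of a methyl ketone with a non-enolisable aldehyde, well known for free salicylaldehydes; E1cB dehydration gives the E-enone, and the quaternary propargylic carbon rules out alkyne–allene isomerisation in base.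

**Step 5**
Reactants: 8
Product: 10 (1R)-3-[2-hydroxy-4-(3-methylbut-2-enyloxy)phenyl]-1-[3-(3-methylbut-2-enyloxy)-4-(2-methylbut-3-yn-2-yloxy)phenyl]propan-1-ol, via dihydrochalcone 9 (not isolated)
Conditions: RuCl[(R,R)-TsDPEN](p-cymene) (2 mol %), HCO2H/Et3N (5:2), EtOAc, 40 °C
Reagents that add atoms: none
Why: Tandem Noyori-type asymmetric transfer hydrogenation of a chalcone, in which the nucleophilic Ru–H first adds 1,4 to give 9 and then reduces the aryl alkyl ketone through the outer-sphere six-membered transition state whose arene CH/π contact makes the (R,R)-ligand deliver the (R)-carbinol, while the unpolarised alkenes and the alkyne should not react.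

**Step 6**
Reactants: 10
Product: 11 (2S)-7,5'-bis(3-methylbut-2-enyloxy)-4'-(2-methylbut-3-yn-2-yloxy)flavan
Conditions: PPh3, DIAD, toluene (0.02 M), 0 °C
Reagents that add atoms: none
Why: Intramolecular Mitsunobu etherification, a 6-exo-tet SN2 displacement of the alkoxyphosphonium group by the ortho phenoxide that inverts C2 from (R) to (S); the non-polar solvent and low temperature are chosen to hold back ionisation of the para-alkoxybenzylic centre.

**Step 7**
Reactants: 11
Product: 16 kazinol H, via allenylphenol 12 (not isolated), via o-quinone methide 13 (not isolated), via chromene bis(prenyl ether) 14 (not isolated), via ortho-dienone 15 (not isolated)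
Conditions: PhNEt2 (degassed, 0.02 M), 200 °C, sealed tube, Ar
Reagents that add atoms: none
Why: On heating, the aryl 1,1-dimethylpropargyl ether undergoes a propargyl Claisen [3,3] shift to C3', tautomerises to allenylphenol 12 and passes by a [1,5]-H shift into the vinylogous o-quinone methide 13. The 2H-pyran ring then closes by a thermally allowed disrotatory oxa-6π electrocyclisation of the O4'=C4'–C3'=C4''–C3''=C2'' array (O4'–C2'' bond, six-membered ring, B ring rearomatised) to give 14, which is the classical thermal chromene synthesis. In the same vessel the O7 prenyl ether undergoes an ortho aromatic Claisen shift with allyl inversion that bonds the quaternary CMe2 carbon to C6, and the O5' prenyl ether takes the Claisen–Cope (para-Claisen) path through dienone 15, whose second [3,3] shift carries the unit on to C2' as a linear prenyl group before tautomerisation frees the 5'-OH; both are known behaviour of aryl prenyl ethers under these conditions, and the order of the two prenyl shifts is immaterial. No lasting stereocentre is created and C2 lies outside every pericyclic array; because O4' stays etherified and the freed 5'-OH is meta to C1', no quinone methide can open the O1–C2 bond, so (2S) should be retained. Three site selectivities are needed: C3' over C5' is enforced by the oxygen on C5'; C6 over C8 rests on the crowding of C8 between O1 and O7 towards a tertiary terminus and on the alkylated para carbon C4a, which makes any Cope excursion reversible so that the unit can settle only at an ortho carbon; C2' over C6' rests on the strain of 15, whose CMe2 group is pressed against the chroman substituent on C1' so that the unimolecular Cope shift should outrun bimolecular tautomerisation, and on the fact that the alternative dienone at C4' has no hydrogen to lose and leads to C2' as well. The step is a pure isomerisation (C30H36O4), so the three migrating groups serve as the phenol protection up to this point and no helper has to be removed afterwards.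

**Compound list**

1 | 3,4-dihydroxyacetophenone | CC(=O)c1ccc(O)c(O)c1 | starting material
2 | 3-chloro-3-methylbut-1-yne | C#CC(C)(C)Cl | starting material
3 | 1-[3-hydroxy-4-(2-methylbut-3-yn-2-yloxy)phenyl]ethanone | CC(=O)c1ccc(OC(C)(C)C#C)c(O)c1 | intermediate
4 | prenyl bromide (1-bromo-3-methylbut-2-ene) | CC(C)=CCBr | starting material
5 | 1-[3-(3-methylbut-2-enyloxy)-4-(2-methylbut-3-yn-2-yloxy)phenyl]ethanone | CC(=O)c1ccc(OC(C)(C)C#C)c(OCC=C(C)C)c1 | intermediate
6 | 2,4-dihydroxybenzaldehyde | O=Cc1ccc(O)cc1O | starting material
7 | 2-hydroxy-4-(3-methylbut-2-enyloxy)benzaldehyde | O=Cc1ccc(OCC=C(C)C)cc1O | intermediate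
8 | (E)-2-hydroxychalcone bearing the three ether groups | CC(C)=CCOc1ccc(/C=C/C(=O)c2ccc(OC(C)(C)C#C)c(OCC=C(C)C)c2)c(O)c1 | intermediate
9 | dihydrochalcone (saturated ketone of 8), not isolated | CC(C)=CCOc1ccc(CCC(=O)c2ccc(OC(C)(C)C#C)c(OCC=C(C)C)c2)c(O)c1 | intermediate
10 | (1R)-1,3-diarylpropan-1-ol | CC(C)=CCOc1ccc(CC[C@@H](O)c2ccc(OC(C)(C)C#C)c(OCC=C(C)C)c2)c(O)c1 | intermediate
11 | (2S)-7,5'-bis(prenyloxy)-4'-(1,1-dimethylpropargyloxy)flavan | CC(C)=CCOc1ccc2c(c1)O[C@H](c1ccc(OC(C)(C)C#C)c(OCC=C(C)C)c1)CC2 | intermediate
12 | (2S)-4'-hydroxy-3'-(3-methylbuta-1,2-dienyl)-7,5'-bis(prenyloxy)flavan (allenylphenol), not isolated | CC(C)=CCOc1ccc2c(c1)O[C@H](c1cc(C=C=C(C)C)c(O)c(OCC=C(C)C)c1)CC2 | intermediate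
13 | o-quinone methide (C4'=O, C3'=CH–CH=CMe2), not isolated | CC(C)=CCOc1ccc2c(c1)O[C@H](C1=CC(=CC=C(C)C)C(=O)C(OCC=C(C)C)=C1)CC2 | intermediate
14 | (2S)-chromene with prenyl ethers still on O7 and O5', not isolated | CC(C)=CCOc1ccc2c(c1)O[C@H](c1cc(OCC=C(C)C)c3c(c1)C=CC(C)(C)O3)CC2 | intermediate
15 | B-ring ortho-dienone (C5'=O, C6' sp3 with 1,1-dimethylallyl, configuration at C6' open), A ring already rearranged, not isolated | C=CC(C)(C)c1cc2c(cc1O)O[C@H](C3=CC4=C(OC(C)(C)C=C4)C(=O)C3C(C)(C)C=C)CC2 | intermediate
16 | kazinol H, (2S) | C=CC(C)(C)c1cc2c(cc1O)O[C@H](c1cc(O)c3c(c1CC=C(C)C)C=CC(C)(C)O3)CC2 | target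

**Step count and risks**

Total steps: 7. Longest linear sequence: 6 (steps 1, 2, 4, 5, 6, 7).

**Step 7.**
- What may go wrong:
  - Tautomerisation of the C6' dienone may outrun the Cope shift (ortho capture in the B ring).
  - The A-ring unit may settle at C8.
  - The prenyl ethers may fragment with loss of isoprene.
  - The freed 6-(1,1-dimethylallyl)phenol may isomerise further (abnormal Claisen) on long heating.
- Fallback: the B-ring prenyl group is placed by cross-coupling before the fragments are joined, instead of being asked to migrate. The route sets out from 3. Silylation (TBSCl, imidazole, DMF) gives 1-[3-(tert-butyldimethylsilyloxy)-4-(2-methylbut-3-yn-2-yloxy)phenyl]ethanone F1. NBS in MeCN should brominate the dialkoxyarene para to the silyloxy group to give the 2-bromo ketone F2. A base-free and copper-free Stille coupling with tributyl(3-methylbut-2-enyl)stannane (Pd(PPh3)4, DMF, 80 °C) gives the 2-prenyl ketone F3. Claisen–Schmidt condensation with 7 in KOH/EtOH, in which the silyl ether is shed, gives the 5-hydroxy-2-prenyl chalcone F4. The tandem transfer hydrogenation of step 5 gives, through the dihydrochalcone F5, the (R)-carbinol F6. Mitsunobu closure at high dilution gives the (2S)-5'-hydroxy-2'-prenyl flavan F7. Heating F7 as in step 7 then needs only the propargyl Claisen/oxa-6π cascade, which is still the last ring closure, and the A-ring ortho-Claisen shift. It comes back to the route at 16.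

**Step 6.**
- What may go wrong:
  - The alkoxyphosphonium salt of the para-alkoxybenzylic carbinol may partly ionise, which erodes the enantiomeric purity.
  - Elimination to the styrene may compete.
- Fallback: the ring is closed at the arene carbon C8a, so the carbinol C–O bond is never broken. The route sets out from 5 and 4. Commercial 2-bromo-4-hydroxybenzaldehyde is O-prenylated with 4 (K2CO3, acetone) to 2-bromo-4-(3-methylbut-2-enyloxy)benzaldehyde F8. Claisen–Schmidt condensation with 5 gives the bromochalcone F9. Tandem transfer hydrogenation with the (S,S)-catalyst gives, through the bromo dihydrochalcone F10, the (S)-carbinol F11. A Buchwald–Hartwig-type intramolecular C–O coupling then forms O1–C8a with retention and comes back to the route at 11. Its conditions are Pd(OAc)2, a bulky di-tert-butylbiarylphosphine, Cs2CO3 and dilute toluene at 65 °C, with no copper and no amine so that the alkyne C–H stays a bystander.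

**Step 5.**
- What may go wrong:
  - 1,2-Reduction of the electron-rich enone may compete and give the allylic alcohol, which then cyclises.
  - The hemiketal form of 9 may dehydrate in the acidic medium.
  - Hydride transfer may stall.
- Fallback: the two reductions are separated and moved to boron hydride chemistry. The route sets out from 8. Catecholborane (THF, room temperature; the phenol is borylated first) effects conjugate reduction of the s-cis enone, and 9 is isolated after work-up. Corey–Bakshi–Shibata reduction with (S)-Me-CBS and catecholborane (toluene, −78 to −40 °C) then gives the (R)-carbinol and comes back to the route at 10.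

**Further compounds**

F1 | step 7 | 1-[3-(tert-butyldimethylsilyloxy)-4-(2-methylbut-3-yn-2-yloxy)phenyl]ethanone | CC(=O)c1ccc(OC(C)(C)C#C)c(O[Si](C)(C)C(C)(C)C)c1
F2 | step 7 | 1-[2-bromo-5-(tert-butyldimethylsilyloxy)-4-(2-methylbut-3-yn-2-yloxy)phenyl]ethanone | CC(=O)c1cc(O[Si](C)(C)C(C)(C)C)c(OC(C)(C)C#C)cc1Br
F3 | step 7 | 1-[5-(tert-butyldimethylsilyloxy)-2-(3-methylbut-2-enyl)-4-(2-methylbut-3-yn-2-yloxy)phenyl]ethanone | CC(=O)c1cc(O[Si](C)(C)C(C)(C)C)c(OC(C)(C)C#C)cc1CC=C(C)C
F4 | step 7 | (E)-chalcone with 5-hydroxy-2-prenyl-4-(1,1-dimethylpropargyloxy)phenyl ketone part | CC(C)=CCOc1ccc(/C=C/C(=O)c2cc(O)c(OC(C)(C)C#C)cc2CC=C(C)C)c(O)c1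
F5 | step 7 | dihydrochalcone of F4 | CC(C)=CCOc1ccc(CCC(=O)c2cc(O)c(OC(C)(C)C#C)cc2CC=C(C)C)c(O)c1
F6 | step 7 | (1R)-carbinol of F5 | CC(C)=CCOc1ccc(CC[C@@H](O)c2cc(O)c(OC(C)(C)C#C)cc2CC=C(C)C)c(O)c1
F7 | step 7 | (2S)-5'-hydroxy-2'-prenyl-4'-(1,1-dimethylpropargyloxy)-7-(prenyloxy)flavan | CC(C)=CCOc1ccc2c(c1)O[C@H](c1cc(O)c(OC(C)(C)C#C)cc1CC=C(C)C)CC2
F8 | step 6 | 2-bromo-4-(3-methylbut-2-enyloxy)benzaldehyde | O=Cc1ccc(OCC=C(C)C)cc1Br
F9 | step 6 | (E)-2-bromochalcone analogue of 8 | CC(C)=CCOc1ccc(/C=C/C(=O)c2ccc(OC(C)(C)C#C)c(OCC=C(C)C)c2)c(Br)c1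
F10 | step 6 | bromo dihydrochalcone | CC(C)=CCOc1ccc(CCC(=O)c2ccc(OC(C)(C)C#C)c(OCC=C(C)C)c2)c(Br)c1
F11 | step 6 | (1S)-3-(2-bromoaryl)-1-arylpropan-1-ol | CC(C)=CCOc1ccc(CC[C@H](O)c2ccc(OC(C)(C)C#C)c(OCC=C(C)C)c2)c(Br)c1
F0 | step 5 | none | none
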